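The C40 chain is cut at the C12'–C13' σ bond between two sp2 carbons. This leaves the ε ring with its C3' palmitate on a C16 (E)-trienyl iodide, and the β ring with its C3 myristate on a C24 heptaenyl pinacol boronate. One final Suzuki–Miyaura coupling joins them with retention at C11'=C12' and C13'=C14'. It completes the conjugated decaene and delivers the mixed diester itself, so the two carbinols never need to be differentiated. The step exploits the unbranched C12'H (from a C11' aldehyde) beside the methyl-branched C13' (from syn borylcupration of but-2-yn-1-ol). C6' is bought with (R)-α-ionone and relays C3'; C3 comes from actinol.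

Key step: step 17

Remark: carotenoid numbering is used (unprimed for the β half, primed for the ε half). (R)-α-Ionone and (4R,6R)-actinol are assumed to be purchasable in enantiopure form. All polyenes are handled under argon in dim light.

Step 1
Reactants: 1 (R)-α-ionone
Product: 2 (2E,4E)-3-methyl-5-[(1R)-2,6,6-trimethylcyclohex-2-en-1-yl]penta-2,4-dienenitrile
Conditions: (EtO)2P(O)CH2CN, NaH, THF, 0 °C to rt; chromatographic removal of the 9'Z isomer
Reagents that add atoms: diethyl cyanomethylphosphonate, N#CCP(=O)(OCC)OCC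
Why: Horner–Wadsworth–Emmons olefination of the methyl ketone with the small stabilised carbanion should favour the 9'E nitrile, and this weakly basic anion should not remove the γ-proton at C6', so the purchased stereocenter is kept.

Step 2
Reactants: 2 dienenitrile
Product: 3 (2E,4E)-3-methyl-5-[(1R)-2,6,6-trimethyl-4-oxocyclohex-2-en-1-yl]penta-2,4-dienenitrile
Conditions: t-BuOOH (70 % aq), Rh2(cap)4 (dirhodium tetracaprolactamate, cat.), 1,2-dichloroethane, 40 °C
Reagents that add atoms: tert-butyl hydroperoxide, CC(C)(C)OO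
Why: Radical allylic C–H oxidation by t-BuOO radicals should attack the only unhindered ring allylic CH2 (C3'), because C6'–H is shielded by the C1' gem-dimethyl and C5' methyl groups and the dienenitrile is electron-poor, while the base-free medium leaves the now vinylogously acidic C6'–H in place.

Step 3
Reactants: 3 keto nitrile
Product: 4 (2E,4E)-5-[(1R,4R)-4-hydroxy-2,6,6-trimethylcyclohex-2-en-1-yl]-3-methylpenta-2,4-dienenitrile (OH trans to the side chain)
Conditions: LiBH(s-Bu)3, THF, −78 °C; then H2O
Reagents that add atoms: none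
Why: In this substrate-controlled 1,2-reduction the bulky hydride should attack C3'=O on the equatorial trajectory, on the face away from the axial C1' methyl group of the half-chair whose C6' chain is pseudoaxial, which places the new OH pseudoaxial and trans to the chain (3'R), while the β,β-disubstituted enone resists 1,4-reduction.

Step 4
Reactants: 4 hydroxy nitrile
Product: 6 (2E,4E)-5-[(1R,4R)-4-hydroxy-2,6,6-trimethylcyclohex-2-en-1-yl]-3-methylpenta-2,4-dienal, via aldimine 5 (not isolated)
Conditions: i-Bu2AlH (2.5 equiv), CH2Cl2, −78 to −40 °C; then aq. KNaC4H4O6 (tartrate), pH 5 buffer, 0 °C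
Reagents that add atoms: water, O
Why: Partial nitrile reduction stops at the N-aluminated aldimine (one equivalent of hydride is consumed by the OH group), and mild buffered hydrolysis should release the enal without ionising the acid-labile allylic C3' alcohol or changing the 9'E geometry.

Step 5
Reactants: 6 hydroxy aldehyde; 7 palmitoyl chloride (hexadecanoyl chloride)
Product: 8 (1R,4R)-4-[(1E,3E)-3-methyl-5-oxopenta-1,3-dien-1-yl]-3,5,5-trimethylcyclohex-2-en-1-yl hexadecanoate
Conditions: pyridine, DMAP (cat.), CH2Cl2, 0 °C to rt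
Reagents that add atoms: none
Why: DMAP-catalysed O-acylation touches only the O–H bond, so C3' keeps its configuration and the palmitate is fixed on the ε ring before the two halves meet.

Step 6
Reactants: 8 palmitoyloxy aldehyde
Product: 9 (1R,4R)-4-[(1E,3E,5E)-6-iodo-3-methylhexa-1,3,5-trien-1-yl]-3,5,5-trimethylcyclohex-2-en-1-yl hexadecanoate
Conditions: CrCl2, CHI3, THF–dioxane, 0 °C to rt, dark
Reagents that add atoms: iodoform, IC(I)I
Why: In the Takai olefination the gem-dichromium carbenoid formed from CHI3 and divalent chromium adds to the aldehyde and eliminates to give the (E)-alkenyl iodide at C11'=C12', while esters and the allylic C–O bond are inert to CrCl2.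

Step 7
Reactants: 10 but-2-yn-1-ol
Product: 11 (2Z)-3-(4,4,5,5-tetramethyl-1,3,2-dioxaborolan-2-yl)but-2-en-1-ol (boron trans to CH2OH)
Conditions: B2pin2, CuCl (cat.), PCy3 (cat.), NaOt-Bu (cat.), MeOH, toluene, rt
Reagents that add atoms: bis(pinacolato)diboron, CC1(C)OB(OC1(C)C)B1OC(C)(C)C(C)(C)O1
Why: In this copper-catalysed formal hydroboration the copper boryl adds syn across the alkyne with boron on the carbon remote from the propargylic oxygen (future C13'), and MeOH protonates the C–Cu bond with retention, which fixes boron trans and methyl cis to the chain.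

Step 8
Reactants: 11 boryl butenol
Product: 12 (2Z)-3-(4,4,5,5-tetramethyl-1,3,2-dioxaborolan-2-yl)but-2-enal
Conditions: activated MnO2, CH2Cl2, rt
Reagents that add atoms: none
Why: MnO2 oxidises the allylic alcohol selectively and should leave the C–B bond and the alkene geometry untouched.

Step 9
Reactants: 12 boryl butenal
Product: 13 (2E,4Z)-5-(4,4,5,5-tetramethyl-1,3,2-dioxaborolan-2-yl)hexa-2,4-dienal
Conditions: Ph3P=CHCHO, toluene, 80 °C
Reagents that add atoms: (triphenylphosphoranylidene)acetaldehyde, O=CC=P(c1ccccc1)(c1ccccc1)c1ccccc1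
Why: Wittig olefination with the stabilised formylmethylene ylide should give the E alkene (C15'=C15), and a slight deficit of ylide limits a second homologation.

Step 10
Reactants: 13 boryl dienal
Product: 14 (2E,4E,6Z)-2-methyl-7-(4,4,5,5-tetramethyl-1,3,2-dioxaborolan-2-yl)octa-2,4,6-trienal
Conditions: Ph3P=C(CH3)CHO, toluene, 95 °C
Reagents that add atoms: 2-(triphenylphosphoranylidene)propanal, CC(C=O)=P(c1ccccc1)(c1ccccc1)c1ccccc1
Why: Wittig olefination with the α-methyl stabilised ylide should form the trisubstituted C13=C14 bond with the formyl group trans to the chain (E), and the α-branched enal formed is too unreactive to be homologated again.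

Step 11
Reactants: 15 (2E)-3-methylpent-2-en-4-yn-1-ol
Product: 16 diethyl [(2E)-3-methylpent-2-en-4-yn-1-yl]phosphonate
Conditions: P(OEt)3, ZnI2, THF, reflux
Reagents that add atoms: triethyl phosphite, CCOP(OCC)OCC
Why: The ZnI2-mediated Michaelis–Arbuzov-type phosphonylation converts a primary allylic alcohol directly, with substitution at the primary carbon, and should leave the E alkene and the terminal alkyne unchanged.

Step 12
Reactants: 16 enynyl phosphonate
Product: 17 diethyl [(2E,4E)-3-methyl-5-(tributylstannyl)penta-2,4-dien-1-yl]phosphonate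
Conditions: Bu3SnH, PdCl2(PPh3)2 (cat.), THF, 0 °C to rt
Reagents that add atoms: tributyltin hydride, CCCC[SnH](CCCC)CCCC
Why: Palladium-catalysed syn hydrostannation should place tin on the terminal alkyne carbon, because the internal carbon is shielded by the branched C9, and so gives the (E)-alkenylstannane (C7=C8).

Step 13
Reactants: 18 (4R,6R)-actinol, (4R,6R)-4-hydroxy-2,2,6-trimethylcyclohexanone; 19 myristoyl chloride (tetradecanoyl chloride)
Product: 20 (1R,3R)-3,5,5-trimethyl-4-oxocyclohexyl tetradecanoate
Conditions: pyridine, DMAP (cat.), CH2Cl2, 0 °C to rt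
Reagents that add atoms: none
Why: DMAP-catalysed O-acylation fixes the myristate on the β-ring precursor with retention at C3, and the acyloxy group is γ to the ketone and cannot be lost by β-elimination.

Step 14
Reactants: 20 actinol myristate
Product: 22 (1R)-3,5,5-trimethyl-4-{[(trifluoromethyl)sulfonyl]oxy}cyclohex-3-en-1-yl tetradecanoate, via potassium enolate 21 (not isolated)
Conditions: KN(SiMe3)2, THF, −78 to 0 °C; then PhNTf2, −78 °C to rt
Reagents that add atoms: N-phenylbis(trifluoromethanesulfonimide), O=S(=O)(N(c1ccccc1)S(=O)(=O)C(F)(F)F)C(F)(F)F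
Why: Reversible deprotonation by the silazide should settle on the more acidic ketone, which can enolise only towards C5 because C1 is quaternary, and O-sulfonylation then gives the single possible tetrasubstituted enol triflate, in which C3 is untouched and the C5 stereocenter is erased on purpose.

Step 15
Reactants: 22 enol triflate; 17 stannyl dienyl phosphonate
Product: 23 diethyl {(2E,4E)-3-methyl-5-[(4R)-2,6,6-trimethyl-4-(tetradecanoyloxy)cyclohex-1-en-1-yl]penta-2,4-dien-1-yl}phosphonate
Conditions: Pd2(dba)3·CHCl3 (cat.), AsPh3, NMP, 65 °C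
Reagents that add atoms: none
Why: Stille coupling of the hindered enol triflate forms C6–C7 with retention of the stannane geometry, the weakly bound AsPh3 ligand in polar NMP speeds the transmetalation, and the neutral medium spares the ester and the phosphonate.

Step 16
Reactants: 23 C15 phosphonate; 14 boryl trienal
Product: 25 (1R)-3,5,5-trimethyl-4-[(1E,3E,5E,7E,9E,11Z)-3,7-dimethyl-12-(4,4,5,5-tetramethyl-1,3,2-dioxaborolan-2-yl)trideca-1,3,5,7,9,11-hexaen-1-yl]cyclohex-3-en-1-yl tetradecanoate, via sodium phosphonate carbanion 24 (not isolated)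
Conditions: NaN(SiMe3)2 (1.0 equiv), THF–DMPU, −78 °C; then 14, −78 to 0 °C
Reagents that add atoms: none
Why: Horner–Wadsworth–Emmons olefination of the trienyl-conjugated phosphonate, which is far more acidic than the ester α-CH2, with the non-enolisable enal should form C11=C12 with E geometry, and the pinacol boronate tolerates the short exposure to the carbanion.

Step 17
Reactants: 9 C16 trienyl iodide; 25 C24 heptaenyl boronate
Product: 26 (3R,3'R,6'R)-lutein 3-O-myristate 3'-O-palmitate, (3R,3'R,6'R)-3-(tetradecanoyloxy)-β,ε-caroten-3'-yl hexadecanoate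
Conditions: Pd(OAc)2 (5 mol %), SPhos (10 mol %), K3PO4 (3 M aq), THF, degassed, rt, dark
Reagents that add atoms: none
Why: Zerovalent palladium (from Pd(OAc)2 and SPhos) inserts into the C12'–iodine bond of 9 with retention, the C13' boronate of 25 is activated by phosphate/hydroxide and hands its alkenyl group to palladium with retention, and reductive elimination forms the C12'–C13' σ bond. The closest known reaction type is the Suzuki–Miyaura coupling of an alkenyl iodide with an alkenyl boronate as used for stereoretentive polyene assembly. No ring is closed and no stereocenter is formed; C3, C3' and C6' are spectators, and the E geometry on both sides of the new bond is inherited from step 6 (C11'=C12') and step 7 (C13'=C14') because every elementary step is stereospecific. The chemoselectivity needed is insertion into the C(sp2)–iodine bond rather than ionisation of the allylic C3' palmitate, and it is secured by the far higher reactivity of the unhindered alkenyl iodide at room temperature compared with a secondary cyclohexenyl ester next to a trisubstituted alkene. Aqueous K3PO4 in THF is too weak a base to saponify the two secondary fatty esters or to remove the doubly allylic C6'–H, so the ε-ring double bond should not move into conjugation. Because each half already carries its own acyl group, the coupling product is the target and nothing has to be done to the sensitive decaene afterwards.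

Compound list
1 | (R)-α-ionone, (3E)-4-[(1R)-2,6,6-trimethylcyclohex-2-en-1-yl]but-3-en-2-one | C1C=C(C)[C@H](/C=C/C(C)=O)C(C)(C)C1 | starting material
2 | (2E,4E)-3-methyl-5-[(1R)-2,6,6-trimethylcyclohex-2-en-1-yl]penta-2,4-dienenitrile | C1C=C(C)[C@H](/C=C/C(C)=C/C#N)C(C)(C)C1 | intermediate
3 | (2E,4E)-3-methyl-5-[(1R)-2,6,6-trimethyl-4-oxocyclohex-2-en-1-yl]penta-2,4-dienenitrile | O=C1C=C(C)[C@H](/C=C/C(C)=C/C#N)C(C)(C)C1 | intermediate
4 | (2E,4E)-5-[(1R,4R)-4-hydroxy-2,6,6-trimethylcyclohex-2-en-1-yl]-3-methylpenta-2,4-dienenitrile | O[C@H]1C=C(C)[C@H](/C=C/C(C)=C/C#N)C(C)(C)C1 | intermediate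
5 | (2E,4E)-5-[(1R,4R)-4-hydroxy-2,6,6-trimethylcyclohex-2-en-1-yl]-3-methylpenta-2,4-dien-1-imine (aluminium-bound in the flask, not isolated) | O[C@H]1C=C(C)[C@H](/C=C/C(C)=C/C=N)C(C)(C)C1 | intermediate
6 | (2E,4E)-5-[(1R,4R)-4-hydroxy-2,6,6-trimethylcyclohex-2-en-1-yl]-3-methylpenta-2,4-dienal | O[C@H]1C=C(C)[C@H](/C=C/C(C)=C/C=O)C(C)(C)C1 | intermediate
7 | palmitoyl chloride (hexadecanoyl chloride) | CCCCCCCCCCCCCCCC(=O)Cl | starting material
8 | (1R,4R)-4-[(1E,3E)-3-methyl-5-oxopenta-1,3-dien-1-yl]-3,5,5-trimethylcyclohex-2-en-1-yl hexadecanoate | CCCCCCCCCCCCCCCC(=O)O[C@H]1C=C(C)[C@H](/C=C/C(C)=C/C=O)C(C)(C)C1 | intermediate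
9 | (1R,4R)-4-[(1E,3E,5E)-6-iodo-3-methylhexa-1,3,5-trien-1-yl]-3,5,5-trimethylcyclohex-2-en-1-yl hexadecanoate | CCCCCCCCCCCCCCCC(=O)O[C@H]1C=C(C)[C@H](/C=C/C(C)=C/C=C/I)C(C)(C)C1 | intermediate
10 | but-2-yn-1-ol | CC#CCO | starting material
11 | (2Z)-3-(4,4,5,5-tetramethyl-1,3,2-dioxaborolan-2-yl)but-2-en-1-ol | C(/C)(=C/CO)B1OC(C)(C)C(C)(C)O1 | intermediate
12 | (2Z)-3-(4,4,5,5-tetramethyl-1,3,2-dioxaborolan-2-yl)but-2-enal | C(/C)(=C/C=O)B1OC(C)(C)C(C)(C)O1 | intermediate
13 | (2E,4Z)-5-(4,4,5,5-tetramethyl-1,3,2-dioxaborolan-2-yl)hexa-2,4-dienal | C(/C)(=C/C=C/C=O)B1OC(C)(C)C(C)(C)O1 | intermediate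
14 | (2E,4E,6Z)-2-methyl-7-(4,4,5,5-tetramethyl-1,3,2-dioxaborolan-2-yl)octa-2,4,6-trienal | C(/C)(=C/C=C/C=C(C)/C=O)B1OC(C)(C)C(C)(C)O1 | intermediate
15 | (2E)-3-methylpent-2-en-4-yn-1-ol | C#C/C(C)=C/CO | starting material
16 | diethyl [(2E)-3-methylpent-2-en-4-yn-1-yl]phosphonate | C#C/C(C)=C/CP(=O)(OCC)OCC | intermediate
17 | diethyl [(2E,4E)-3-methyl-5-(tributylstannyl)penta-2,4-dien-1-yl]phosphonate | CCCC[Sn](CCCC)(CCCC)/C=C/C(C)=C/CP(=O)(OCC)OCC | intermediate
18 | (4R,6R)-actinol, (4R,6R)-4-hydroxy-2,2,6-trimethylcyclohexanone | O=C1[C@H](C)C[C@@H](O)CC1(C)C | starting material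
19 | myristoyl chloride (tetradecanoyl chloride) | CCCCCCCCCCCCCC(=O)Cl | starting material
20 | (1R,3R)-3,5,5-trimethyl-4-oxocyclohexyl tetradecanoate | O=C1[C@H](C)C[C@@H](OC(=O)CCCCCCCCCCCCC)CC1(C)C | intermediate
21 | potassium enolate of 20 (not isolated) | [K+].[O-]C1=C(C)C[C@@H](OC(=O)CCCCCCCCCCCCC)CC1(C)C | intermediate
22 | (1R)-3,5,5-trimethyl-4-{[(trifluoromethyl)sulfonyl]oxy}cyclohex-3-en-1-yl tetradecanoate | O=S(=O)(OC1=C(C)C[C@@H](OC(=O)CCCCCCCCCCCCC)CC1(C)C)C(F)(F)F | intermediate
23 | diethyl {(2E,4E)-3-methyl-5-[(4R)-2,6,6-trimethyl-4-(tetradecanoyloxy)cyclohex-1-en-1-yl]penta-2,4-dien-1-yl}phosphonate | CCOP(=O)(OCC)C/C=C(C)/C=C/C1=C(C)C[C@@H](OC(=O)CCCCCCCCCCCCC)CC1(C)C | intermediate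
24 | sodium carbanion of phosphonate 23 (not isolated) | [Na+].CCOP(=O)(OCC)[CH-]/C=C(C)/C=C/C1=C(C)C[C@@H](OC(=O)CCCCCCCCCCCCC)CC1(C)C | intermediate
25 | (1R)-3,5,5-trimethyl-4-[(1E,3E,5E,7E,9E,11Z)-3,7-dimethyl-12-(4,4,5,5-tetramethyl-1,3,2-dioxaborolan-2-yl)trideca-1,3,5,7,9,11-hexaen-1-yl]cyclohex-3-en-1-yl tetradecanoate | C(/C)(=C/C=C/C=C(C)/C=C/C=C(C)/C=C/C1=C(C)C[C@@H](OC(=O)CCCCCCCCCCCCC)CC1(C)C)B2OC(C)(C)C(C)(C)O2 | intermediate
26 | (3R,3'R,6'R)-lutein 3-O-myristate 3'-O-palmitate | CCCCCCCCCCCCCCCC(=O)O[C@H]1C=C(C)[C@H](/C=C/C(C)=C/C=C/C(C)=C/C=C/C=C(C)/C=C/C=C(C)/C=C/C2=C(C)C[C@@H](OC(=O)CCCCCCCCCCCCC)CC2(C)C)C(C)(C)C1 | target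

Total step count: 17 steps.
Longest linear sequence: 7 steps (1 → 2 → 3 → 4 → 6 → 8 → 9 → 26).

Steps most likely to fail

Step 17. The electron-rich heptaenyl boronate may lose boron by protonolysis, or may transfer its hindered α-methyl alkenyl group too slowly. The iodide would then decompose, or double bonds would scramble. The fallback sets out from 9 and 14 and comes back at 26. The same C12'–C13' bond is made earlier, on the small and electron-poor boronate. Iodide 9 is coupled with trienal boronate 14 (Pd(OAc)2, SPhos, aq K3PO4, THF, rt). This should give the C25 aldehyde (1R,4R)-4-[(1E,3E,5E,7E,9E,11E)-3,7,12-trimethyl-13-oxotrideca-1,3,5,7,9,11-hexaen-1-yl]-3,5,5-trimethylcyclohex-2-en-1-yl hexadecanoate F1. The last bond formed then becomes C11=C12. Carbanion 24, made from 23 with NaN(SiMe3)2 in THF–DMPU at −78 °C, is added to F1 in a Horner–Wadsworth–Emmons olefination that should give 26.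

Step 3. Facial selectivity of the hydride delivery may be poor, or conjugate reduction may compete. The fallback sets out from 3 and comes back at 8, and it no longer depends on the face of attack. Compound 3 is reduced at the ketone and the nitrile in one operation with i-Bu2AlH and hydrolysed as in step 4. This gives 6 together with its C3' epimer (2E,4E)-5-[(1R,4S)-4-hydroxy-2,6,6-trimethylcyclohex-2-en-1-yl]-3-methylpenta-2,4-dienal F2, and the two are separated by chromatography. Compound 6 is acylated as in step 5. F2 is esterified with palmitic acid under Mitsunobu conditions (PPh3, DIAD, THF, 0 °C). Inversion at C3' should lead to the same ester 8, so both epimers converge.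

Step 14. The ester α-CH2 may be deprotonated faster than the hindered tertiary C5–H of the ketone. That would lead to Claisen-type condensation, loss of the acyl group or low conversion. The fallback sets out from 18 and comes back at 22, and it installs the acyl group only after the enolate chemistry:
- Compound 18 is silylated (Et3SiCl, imidazole, DMF) to (4R,6R)-2,2,6-trimethyl-4-(triethylsilyloxy)cyclohexanone F3.
- F3 is converted (KN(SiMe3)2, then PhNTf2) into (4R)-2,6,6-trimethyl-4-(triethylsilyloxy)cyclohex-1-en-1-yl trifluoromethanesulfonate F4.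
- F4 is desilylated with AcOH–THF–H2O to (4R)-4-hydroxy-2,6,6-trimethylcyclohex-1-en-1-yl trifluoromethanesulfonate F5.
- F5 is acylated with 19 (pyridine, DMAP) to give 22.

Further compounds
F1 | step 17 | (1R,4R)-4-[(1E,3E,5E,7E,9E,11E)-3,7,12-trimethyl-13-oxotrideca-1,3,5,7,9,11-hexaen-1-yl]-3,5,5-trimethylcyclohex-2-en-1-yl hexadecanoate | CCCCCCCCCCCCCCCC(=O)O[C@H]1C=C(C)[C@H](/C=C/C(C)=C/C=C/C(C)=C/C=C/C=C(C)/C=O)C(C)(C)C1
F2 | step 3 | (2E,4E)-5-[(1R,4S)-4-hydroxy-2,6,6-trimethylcyclohex-2-en-1-yl]-3-methylpenta-2,4-dienal | O[C@@H]1C=C(C)[C@H](/C=C/C(C)=C/C=O)C(C)(C)C1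
F3 | step 14 | (4R,6R)-2,2,6-trimethyl-4-(triethylsilyloxy)cyclohexanone | O=C1[C@H](C)C[C@@H](O[Si](CC)(CC)CC)CC1(C)C
F4 | step 14 | (4R)-2,6,6-trimethyl-4-(triethylsilyloxy)cyclohex-1-en-1-yl trifluoromethanesulfonate | O=S(=O)(OC1=C(C)C[C@@H](O[Si](CC)(CC)CC)CC1(C)C)C(F)(F)F
F5 | step 14 | (4R)-4-hydroxy-2,6,6-trimethylcyclohex-1-en-1-yl trifluoromethanesulfonate | O=S(=O)(OC1=C(C)C[C@@H](O)CC1(C)C)C(F)(F)F
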